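Assumption: commercial (R)-3-bromo-2-methylpropan-1-ol of at least 98% ee supplies the only stereocentre, and the target (halitulin) is isolated as the free base under argon.

## Retrosynthetic overview
1. After a final global O-debenzylation, the pyrrole is cut at both C–N bonds. Its C3–C4 bond forms in the same pot. This gives one primary amine and two molecules of a quinolin-5-ylacetaldehyde.
2. The azecane is cut at N–C10 (ring closure by anti-Markovnikov hydroamination of a terminal alkene with the secondary amine) and at N–C2 (SN2 on a chiral-pool alcohol).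
3. The C3 stereocentre is bought in the bromo alcohol, and the C10 chain comes from one copper-catalysed Grignard coupling.
4. The quinoline rings are bought intact as clioquinol. C7–O is made by Ullmann coupling at the C–I bond, and the C5 side chain is attached at the C–Cl bond.
5. Ring order: quinolines (purchased), then the azecane, then the pyrrole last.

## Route

Step 1
Reactants: 1 6-bromohex-1-ene; 2 (R)-3-bromo-2-methylpropan-1-ol
Product: 4 (S)-2-methylnon-8-en-1-ol, via hex-5-enylmagnesium bromide 3 (not isolated)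
Conditions: 1 (2.8 equiv), Mg, THF, rt; then 2, Li2CuCl4 (5 mol%), THF, -20 to 0 °C; aq NH4Cl
Reagents that add atoms: none
Why: Kochi-type copper-catalysed sp3–sp3 Grignard coupling, in which the first equivalent of 3 only deprotonates the OH, the primary C–Br bond is then substituted, and the stereocentre is not a reacting centre (the descriptor changes from R to S only because the CIP priorities change).

Step 2
Reactants: 4 (S)-2-methylnon-8-en-1-ol; 5 tert-butyl (3-aminopropyl)carbamate
Product: 7 tert-butyl (S)-{3-[(2-methylnon-8-en-1-yl)amino]propyl}carbamate, via alkyl triflate 6 (not isolated)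
Conditions: Tf2O (1.1 equiv), 2,6-lutidine (1.5 equiv), CH2Cl2, -78 °C; then 5 (4 equiv), -78 °C to rt
Reagents that add atoms: none
Why: SN2 N-alkylation through a primary triflate made in situ forms N–C2 below 0 °C without touching the adjacent stereocentre, and the excess of 5 suppresses dialkylation.

Step 3
Reactants: 7 tert-butyl (S)-{3-[(2-methylnon-8-en-1-yl)amino]propyl}carbamate
Product: 8 tert-butyl {3-[(3S)-3-methylazecan-1-yl]propyl}carbamate
Conditions: [Ir(dF(Me)ppy)2(dtbbpy)]PF6 (5 mol%), 2,4,6-triisopropylbenzenethiol (1 equiv), degassed toluene (2 mM), 450 nm LEDs, recirculating flow coil, 30 °C, 48 h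
Reagents that add atoms: none
Why: Proposed new method: the ten-membered ring is closed by an intramolecular anti-Markovnikov aminium-radical hydroamination, in which the excited trivalent iridium photocatalyst oxidises the secondary amine of 7 to its aminium radical cation, this electrophilic N-radical adds 10-endo to the terminal alkene carbon (forming N–C10), the secondary C-radical takes H from the hindered thiol, and divalent iridium reduces the thiyl radical to close both cycles; every unproductive event (back electron transfer, H return from the thiol, 1,5-H shift followed by thiol repair) regenerates 7, and the rate depends on photon flux rather than on a slow bimolecular catalyst–alkene step, so the reaction can run at 2 mM where ring closure should outrun oligomerisation; the bulky thiol limits thiol-ene addition and C3 is not a reacting centre; the closest known reaction type is the photoredox/thiol-catalysed intermolecular anti-Markovnikov hydroamination of unactivated alkenes with secondary alkylamines, together with its five- and six-ring intramolecular versions, which has not been shown for medium rings.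

Step 4
Reactants: 8 tert-butyl {3-[(3S)-3-methylazecan-1-yl]propyl}carbamate
Product: 9 3-[(3S)-3-methylazecan-1-yl]propan-1-amine
Conditions: 4 M HCl in dioxane, rt; then aq NaOH, extraction
Reagents that add atoms: none
Why: Acidolytic Boc cleavage frees the primary amine, and nothing else in the molecule is acid-labile.

Step 5
Reactants: 10 clioquinol (5-chloro-7-iodoquinolin-8-ol)
Product: 11 8-(benzyloxy)-5-chloro-7-iodoquinoline
Conditions: BnBr (1.1 equiv), K2CO3, DMF, 40 °C
Reagents that add atoms: benzyl bromide, BrCc1ccccc1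
Why: Williamson ether synthesis on the acidic 8-OH masks the metal-chelating hydroxyquinoline unit.

Step 6
Reactants: 11 8-(benzyloxy)-5-chloro-7-iodoquinoline
Product: 12 7,8-bis(benzyloxy)-5-chloroquinoline
Conditions: CuI (10 mol%), 3,4,7,8-tetramethyl-1,10-phenanthroline (20 mol%), Cs2CO3, BnOH (2 equiv), toluene, 110 °C
Reagents that add atoms: benzyl alcohol, OCc1ccccc1
Why: Ullmann-type copper-catalysed C–O coupling installs the C7 oxygen, because the monovalent copper alkoxide reacts with the C–I bond and leaves the C–Cl bond intact.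

Step 7
Reactants: 12 7,8-bis(benzyloxy)-5-chloroquinoline; 13 (E)-2-(2-ethoxyvinyl)-4,4,5,5-tetramethyl-1,3,2-dioxaborolane
Product: 15 2-[7,8-bis(benzyloxy)quinolin-5-yl]acetaldehyde, via enol ether 14 (not isolated)
Conditions: Pd(OAc)2 (3 mol%), SPhos (6 mol%), K3PO4, dioxane/H2O, 100 °C; phase cut; then 2 M HCl, THF, rt; NaHCO3 work-up; used crude the same day
Reagents that add atoms: water, O
Why: Suzuki–Miyaura coupling works here because SPhos-ligated zerovalent palladium inserts into electron-rich aryl chlorides, and acid hydrolysis of the enol ether then gives the aldehyde while the benzyl ethers survive dilute HCl at rt.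

Step 8
Reactants: 15 2-[7,8-bis(benzyloxy)quinolin-5-yl]acetaldehyde (2.2 equiv); 9 3-[(3S)-3-methylazecan-1-yl]propan-1-amine
Product: 16 5,5'-(1-{3-[(3S)-3-methylazecan-1-yl]propyl}-1H-pyrrole-3,4-diyl)bis[7,8-bis(benzyloxy)quinoline] (tetra-O-benzylhalitulin)
Conditions: AgOAc (4 equiv), NaOAc (2 equiv), THF, 60 °C, N2, dark
Reagents that add atoms: none
Why: In this silver-mediated oxidative enamine homocoupling with Paal–Knorr-type cyclocondensation, 9 and 15 form the enamine, monovalent silver oxidises it (far more easily than the tertiary amine), the radical cations couple at the aryl-bearing carbons, and the 1,4-bis-imine closes both pyrrole C–N bonds; extra AgOAc covers the silver bound by the basic nitrogens.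

Step 9
Reactants: 16 tetra-O-benzylhalitulin
Product: 17 halitulin, 5,5'-(1-{3-[(3S)-3-methylazecan-1-yl]propyl}-1H-pyrrole-3,4-diyl)bis(quinoline-7,8-diol)
Conditions: H2 (1 atm), Pd/C (10%), MeOH/THF, rt; filtration and evaporation under argon
Reagents that add atoms: none
Why: Neutral hydrogenolysis removes all four benzyl ethers, gives only toluene as by-product, needs no aqueous work-up of the air-sensitive bis-catechol, and leaves the quinoline, the pyrrole and the stereocentre untouched at 1 atm.

## Compound list
1 | 6-bromohex-1-ene | C=CCCCCBr | starting material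
2 | (R)-3-bromo-2-methylpropan-1-ol | C[C@H](CO)CBr | starting material
3 | hex-5-enylmagnesium bromide | C=CCCCC[Mg]Br | intermediate
4 | (S)-2-methylnon-8-en-1-ol | C[C@H](CO)CCCCCC=C | intermediate
5 | tert-butyl (3-aminopropyl)carbamate | CC(C)(C)OC(=O)NCCCN | starting material
6 | (S)-2-methylnon-8-en-1-yl trifluoromethanesulfonate | C[C@H](COS(=O)(=O)C(F)(F)F)CCCCCC=C | intermediate
7 | tert-butyl (S)-{3-[(2-methylnon-8-en-1-yl)amino]propyl}carbamate | C[C@H](CNCCCNC(=O)OC(C)(C)C)CCCCCC=C | intermediate
8 | tert-butyl {3-[(3S)-3-methylazecan-1-yl]propyl}carbamate | C[C@H]1CCCCCCCN(CCCNC(=O)OC(C)(C)C)C1 | intermediate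
9 | 3-[(3S)-3-methylazecan-1-yl]propan-1-amine | C[C@H]1CCCCCCCN(CCCN)C1 | intermediate
10 | clioquinol, 5-chloro-7-iodoquinolin-8-ol | Oc1c(I)cc(Cl)c2cccnc12 | starting material
11 | 8-(benzyloxy)-5-chloro-7-iodoquinoline | Clc1cc(I)c(OCc2ccccc2)c2ncccc12 | intermediate
12 | 7,8-bis(benzyloxy)-5-chloroquinoline | Clc1cc(OCc2ccccc2)c(OCc2ccccc2)c2ncccc12 | intermediate
13 | (E)-2-(2-ethoxyvinyl)-4,4,5,5-tetramethyl-1,3,2-dioxaborolane | CCO/C=C/B1OC(C)(C)C(C)(C)O1 | starting material
14 | (E)-7,8-bis(benzyloxy)-5-(2-ethoxyvinyl)quinoline | CCO/C=C/c1cc(OCc2ccccc2)c(OCc2ccccc2)c2ncccc12 | intermediate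
15 | 2-[7,8-bis(benzyloxy)quinolin-5-yl]acetaldehyde | O=CCc1cc(OCc2ccccc2)c(OCc2ccccc2)c2ncccc12 | intermediate
16 | tetra-O-benzylhalitulin | C[C@H]1CCCCCCCN(CCCn2cc(-c3cc(OCc4ccccc4)c(OCc4ccccc4)c4ncccc34)c(-c3cc(OCc4ccccc4)c(OCc4ccccc4)c4ncccc34)c2)C1 | intermediate
17 | halitulin | C[C@H]1CCCCCCCN(CCCn2cc(-c3cc(O)c(O)c4ncccc34)c(-c3cc(O)c(O)c4ncccc34)c2)C1 | target

## Step count and risks
Total steps: 9. Longest linear sequence: 6 (steps 1, 2, 3, 4, 8, 9).

**Step 3, the new ring closure.**
- Risks: oligomerisation, weak quenching of the photocatalyst at 2 mM, thiol-ene addition, and photo-degradation of the more easily oxidised product.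
- The fallback uses known chemistry, sets out from 5 and 1, and returns at 8.
- Excess 5 is alkylated with 1 (K2CO3, MeCN) to give tert-butyl [3-(hex-5-en-1-ylamino)propyl]carbamate F1.
- Coupling with commercial (S)-2-methylpent-4-enoic acid (EDC, HOBt, CH2Cl2) gives tert-butyl (S)-{3-[N-(hex-5-en-1-yl)-2-methylpent-4-enamido]propyl}carbamate F2.
- Ring-closing metathesis with the second-generation Grubbs catalyst, (H2IMes)(PCy3)Cl2Ru=CHPh (1 mM, toluene, 80 °C), gives the unsaturated lactam tert-butyl {3-[(3S)-3-methyl-2-oxo-3,4,7,8,9,10-hexahydroazecin-1(2H)-yl]propyl}carbamate F3 as an E/Z mixture.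
- Hydrogenation (H2, Pd/C, EtOAc) gives tert-butyl {3-[(3S)-3-methyl-2-oxoazecan-1-yl]propyl}carbamate F4.
- BH3·THF with an ethanolamine work-up reduces the lactam beside the carbamate and gives 8.

**Step 7, the aldehyde.**
- Risks: a sluggish electron-rich aryl chloride, slow hydrolysis of the protonated quinoline enol ether, and self-condensation of 15 in acid.
- The fallback sets out from 12 and returns at 15.
- Suzuki allylation with allylboronic acid pinacol ester (Pd(OAc)2, SPhos, K3PO4, THF/H2O) gives 5-allyl-7,8-bis(benzyloxy)quinoline F5.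
- Lemieux–Johnson cleavage (OsO4 cat., NaIO4, 2,6-lutidine, dioxane/H2O) then releases 15 under near-neutral conditions.

**Step 8, the pyrrole annulation.**
- Risks: silver tied up by five basic nitrogens, aldol loss of 15, and low conversion.
- The fallback sets out from 12, uses 9, and returns at 16. It makes the C3–C4 bond first and leaves a pure C–N condensation for the end.
- Negishi-type coupling of 12 with BrZnCH2CO2tBu (Pd2(dba)3, XPhos, THF, 65 °C) gives tert-butyl 2-[7,8-bis(benzyloxy)quinolin-5-yl]acetate F6.
- Enolate oxidative dimerisation (LiHMDS, then I2, 0.5 equiv, THF, -78 °C) gives di-tert-butyl 2,3-bis[7,8-bis(benzyloxy)quinolin-5-yl]succinate F7 as a dl/meso mixture.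
- LiAlH4 reduction gives 2,3-bis[7,8-bis(benzyloxy)quinolin-5-yl]butane-1,4-diol F8.
- Swern oxidation gives 2,3-bis[7,8-bis(benzyloxy)quinolin-5-yl]succinaldehyde F9.
- Classical Paal–Knorr condensation of F9 with 9 (AcOH cat., toluene, 60 °C) gives 16.

## Further compounds
F1 | step 3 | tert-butyl [3-(hex-5-en-1-ylamino)propyl]carbamate | C=CCCCCNCCCNC(=O)OC(C)(C)C
F2 | step 3 | tert-butyl (S)-{3-[N-(hex-5-en-1-yl)-2-methylpent-4-enamido]propyl}carbamate | C[C@@H](CC=C)C(=O)N(CCCCC=C)CCCNC(=O)OC(C)(C)C
F3 | step 3 | tert-butyl {3-[(3S)-3-methyl-2-oxo-3,4,7,8,9,10-hexahydroazecin-1(2H)-yl]propyl}carbamate (E/Z mixture) | C[C@H]1CC=CCCCCN(CCCNC(=O)OC(C)(C)C)C1=O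
F4 | step 3 | tert-butyl {3-[(3S)-3-methyl-2-oxoazecan-1-yl]propyl}carbamate | C[C@H]1CCCCCCCN(CCCNC(=O)OC(C)(C)C)C1=O
F5 | step 7 | 5-allyl-7,8-bis(benzyloxy)quinoline | C=CCc1cc(OCc2ccccc2)c(OCc2ccccc2)c2ncccc12
F6 | step 8 | tert-butyl 2-[7,8-bis(benzyloxy)quinolin-5-yl]acetate | CC(C)(C)OC(=O)Cc1cc(OCc2ccccc2)c(OCc2ccccc2)c2ncccc12
F7 | step 8 | di-tert-butyl 2,3-bis[7,8-bis(benzyloxy)quinolin-5-yl]succinate (dl/meso mixture) | CC(C)(C)OC(=O)C(c1cc(OCc2ccccc2)c(OCc2ccccc2)c2ncccc12)C(C(=O)OC(C)(C)C)c1cc(OCc2ccccc2)c(OCc2ccccc2)c2ncccc12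
F8 | step 8 | 2,3-bis[7,8-bis(benzyloxy)quinolin-5-yl]butane-1,4-diol (dl/meso mixture) | OCC(c1cc(OCc2ccccc2)c(OCc2ccccc2)c2ncccc12)C(CO)c1cc(OCc2ccccc2)c(OCc2ccccc2)c2ncccc12
F9 | step 8 | 2,3-bis[7,8-bis(benzyloxy)quinolin-5-yl]succinaldehyde (dl/meso mixture) | O=CC(c1cc(OCc2ccccc2)c(OCc2ccccc2)c2ncccc12)C(C=O)c1cc(OCc2ccccc2)c(OCc2ccccc2)c2ncccc12
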